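**The question.** The reagent, charged at 0.500 equiv on the substrate, was what I followed.

| setting | autumn | midnight | spring |
|---|---|---|---|
| substrate | 1.1 M | 1.1 M | 1.1 M |
| reagent | 0.500 equiv | 0.500 equiv | 0.500 equiv |
| free catalyst | 2 mol% | 2 mol% | 2 mol% |
| time | 5.0 h | 5.0 h | 5.0 h |
| remark | at 25 °C until 1.0 h, from then on at 40 °C |  |  |
| temperature |  | 25 °C | 40 °C |

    substrate + free catalyst ⇌ catalyst intermediate A (K1 = 1.4 M⁻¹, k1 = 0.74 M⁻¹ min⁻¹, Ea1 = 71.0 kJ mol⁻¹, ΔH1 = −66.0 kJ mol⁻¹)
    reagent + catalyst intermediate A ⇌ catalyst intermediate B (K2 = 1.3 M⁻¹, k2 = 2.4 M⁻¹ min⁻¹, Ea2 = 40.0 kJ mol⁻¹, ΔH2 = −74.0 kJ mol⁻¹)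
    catalyst intermediate B → free catalyst + product (k3 = 16 min⁻¹, Ea3 = 78.0 kJ mol⁻¹)
    (constants at 25 °C)

- all constants are for 25 °C and move with temperature by the activation energies and enthalpies

1. which flask leads in amount of product, in percent of the substrate charged ("all alike" within 1.5 percentage points) (autumn / midnight / spring / all alike)
2. how much product is there at the end, in percent of the substrate charged: autumn
3. how much product is there at the end, in percent of the substrate charged: midnight
4. how much product is there at the end, in percent of the substrate charged: spring

**The ceiling.** Each product uses one reagent, and reagent is charged at less than substrate, making it the limiting reagent. Product therefore tops out at 50.0% of the substrate charged in every flask.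

**The floor.** I could reckon this by hand for midnight, using the constants as given. Substrate stays at or above 48.0% of its charge even with the catalyst fully loaded, and reagent cannot exceed its whole charge. Taking these two values understates how much catalyst sits as intermediate A. Free catalyst then turns into intermediate A at 0.391 min⁻¹. Intermediate A goes back at 0.529 min⁻¹, and onward at 1.18 min⁻¹, where 89.7% of intermediate B goes forward. So in midnight, once these rates balance, at least 18.6% of the catalyst sits as intermediate A.

The reagent fraction in midnight then decays pseudo-first-order, with a time constant of at most 1.89 h. Multiplying by 2.3 gives 4.36 h, the decade time, the time in which unused reagent falls tenfold. Midnight's run holds 1.15 decades, which leaves at most 7.14% of the reagent and puts the floor at 46.4%.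

**The forecast.** It gave 49.7% for autumn, 49.8% for midnight and 49.7% for spring, so all alike. Its ground was this: “Warming speeds the steps but also weakens the binding equilibria”. Its midnight figure lies inside my bracket: it stands above the floor, and the ceiling stands above it.

**The result.** The flasks gave 49.7%, 49.8% and 49.7% for autumn, midnight and spring, so all alike. Midnight kept 0.37% of its reagent, which corresponds to a decade time of 2.06 h, shorter than my worst case. Midnight's answer moved by 5 points with reagent at 0.449 equiv or 0.551 equiv.

**Earlier reading.** The neighbour is autumn itself, read at 2.0 h. Its charges match midnight's, so I reused the same decade time as an estimate, though that time is reckoned at 25 °C and autumn warms at 1.0 h. That gives 0.459 decades, 34.8% of the reagent left and an estimated floor of 32.6%. Autumn at that reading stood above that floor, with 13% of its reagent left and 43.5% product.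

Its constants were drawn at random within sensible limits; the run is a simulation.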